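**Retrosynthetic overview**
- The target is traced back to a β-hydroxy lactone: the C3 benzylic CH2 comes from hydrogenolysis of a benzylic carbinol, and the phenol is carried as a benzyl ether that falls off in the same operation.
- The carbinol is disconnected at the C3–benzylic carbon bond by a crossed aldol between the lithium enolate of (R)-4-(3,4-dimethoxybenzyl)butyrolactone and 3-benzyloxy-4,5-dimethoxybenzaldehyde; the C4 substituent directs C3 trans.
- The lactone comes from a γ-hydroxy tert-butyl ester, made by Evans alkylation of the N-[3-(3,4-dimethoxyphenyl)propanoyl] derivative of (S)-4-benzyl-2-oxazolidinone with tert-butyl bromoacetate (sets C4).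
- Ring order: both arenes are bought; the only ring made is the γ-lactone, closed before the aldol.

Assumption: 3-hydroxy-4,5-dimethoxybenzaldehyde is bought as a catalog compound, and the carbinol centre of the aldol adduct is carried as an epimer mixture because it is erased in the last step.

**Route**

Step 1
Reactants: 1 3-(3,4-dimethoxyphenyl)propanoic acid; 2 (S)-4-benzyl-2-oxazolidinone
Product: 4 (S)-4-benzyl-3-[3-(3,4-dimethoxyphenyl)propanoyl]oxazolidin-2-one, via mixed pivalic anhydride 3 (not isolated)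
Conditions: PivCl, Et3N, THF, −20 °C; then LiCl, 2, −20 °C → rt
Reagents that add atoms: pivaloyl chloride, CC(C)(C)C(=O)Cl (its acyl group stays in 3 only)
Why: One-pot mixed-anhydride N-acylation; the hindered pivaloyl carbonyl steers the LiCl-activated oxazolidinone to the desired acyl group, and no stereocentre is made.

Step 2
Reactants: 4 (S)-4-benzyl-3-[3-(3,4-dimethoxyphenyl)propanoyl]oxazolidin-2-one; 5 tert-butyl bromoacetate
Product: 7 tert-butyl (R)-3-[(S)-4-benzyl-2-oxooxazolidine-3-carbonyl]-4-(3,4-dimethoxyphenyl)butanoate, via sodium Z-enolate 6 (not isolated)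
Conditions: NaN(SiMe3)2 (1.1 equiv), THF, −78 °C; then 5, −78 → −40 °C
Reagents that add atoms: sodium bis(trimethylsilyl)amide NaN(SiMe3)2, C[Si](C)(C)[N-][Si](C)(C)C.[Na+] (sodium in 6 only)
Why: Evans asymmetric alkylation; the chelated Z-enolate is attacked on the face opposite the auxiliary benzyl group, which sets the future C4 centre as (R) with high diastereoselectivity (minor isomer removed by chromatography or crystallisation).

Step 3
Reactants: 7 tert-butyl (R)-3-[(S)-4-benzyl-2-oxooxazolidine-3-carbonyl]-4-(3,4-dimethoxyphenyl)butanoate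
Product: 9 (R)-4-tert-butoxy-2-(3,4-dimethoxybenzyl)-4-oxobutanoic acid, via peroxy acid 8 (not isolated)
Conditions: LiOH·H2O, 30% H2O2, THF/H2O 3:1, 0 °C; then aq. Na2SO3; then HCl to pH 2
Reagents that add atoms: hydrogen peroxide (as LiOOH), OO (both oxygens in 8, one in 9)
Why: Evans hydroperoxide cleavage; LiOOH attacks only the exocyclic imide carbonyl, leaves the tert-butyl ester alone and does not epimerise the α-centre, and sulfite reduces the peroxy acid to the acid.

Step 4
Reactants: 9 (R)-4-tert-butoxy-2-(3,4-dimethoxybenzyl)-4-oxobutanoic acid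
Product: 10 tert-butyl (R)-4-(3,4-dimethoxyphenyl)-3-(hydroxymethyl)butanoate
Conditions: BH3·SMe2 (1.5 equiv), THF, 0 °C → rt; MeOH quench
Reagents that add atoms: none
Why: Chemoselective borane reduction of a carboxylic acid (via the acyloxyborane) in the presence of an ester; the stereocentre is untouched.

Step 5
Reactants: 10 tert-butyl (R)-4-(3,4-dimethoxyphenyl)-3-(hydroxymethyl)butanoate
Product: 11 (R)-4-(3,4-dimethoxybenzyl)dihydrofuran-2(3H)-one
Conditions: p-TsOH·H2O (10 mol %), toluene, 80 °C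
Reagents that add atoms: none
Why: Acid-catalysed lactonisation of a γ-hydroxy tert-butyl ester to the five-membered ring, with the tert-butyl group leaving as isobutene and water; the centre is now β to the carbonyl and cannot epimerise.

Step 6
Reactants: 12 3-hydroxy-4,5-dimethoxybenzaldehyde
Product: 13 3-(benzyloxy)-4,5-dimethoxybenzaldehyde
Conditions: BnBr, K2CO3, DMF, rt
Reagents that add atoms: benzyl bromide, BrCc1ccccc1
Why: Williamson ether synthesis masks the acidic phenol, which would otherwise quench the enolate in step 7.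

Step 7
Reactants: 11 (R)-4-(3,4-dimethoxybenzyl)dihydrofuran-2(3H)-one; 13 3-(benzyloxy)-4,5-dimethoxybenzaldehyde
Product: 15 (3S,4R)-3-{[3-(benzyloxy)-4,5-dimethoxyphenyl](hydroxy)methyl}-4-(3,4-dimethoxybenzyl)dihydrofuran-2(3H)-one (carbinol epimer mixture), via lithium enolate 14 (not isolated)
Conditions: LiN(iPr)2 (1.1 equiv), THF, −78 °C; then 13, −78 °C, 2 h; AcOH quench at −78 °C
Reagents that add atoms: lithium diisopropylamide LiN(iPr)2, CC(C)[N-]C(C)C.[Li+] (lithium in 14 only)
Why: Directed crossed aldol addition of a lactone enolate to a non-enolisable aldehyde; the aldehyde adds anti to the C4 benzyl group, setting C3 trans to C4 (the ring configuration of the target), and the cold acidic quench prevents retro-aldol.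

Step 8
Reactants: 15 (3S,4R)-3-{[3-(benzyloxy)-4,5-dimethoxyphenyl](hydroxy)methyl}-4-(3,4-dimethoxybenzyl)dihydrofuran-2(3H)-one
Product: 17 (3R,4R)-4-(3,4-dimethoxybenzyl)-3-(3-hydroxy-4,5-dimethoxybenzyl)dihydrofuran-2(3H)-one, via debenzylated carbinol 16 (not isolated)
Conditions: H2 (3 bar), 10% Pd/C, AcOH, HClO4 (cat.), rt
Reagents that add atoms: none
Why: Catalytic hydrogenolysis cleaves the benzyl ether first and then the acid-activated, electron-rich benzylic C–OH bond; both carbinol epimers converge and the two ring centres are not touched (the C3 descriptor changes from S to R only through priority rules).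

**Compound list**

1 | 3-(3,4-dimethoxyphenyl)propanoic acid | COc1ccc(CCC(=O)O)cc1OC | starting material
2 | (S)-4-benzyl-2-oxazolidinone | O=C1N[C@@H](Cc2ccccc2)CO1 | starting material
3 | 3-(3,4-dimethoxyphenyl)propanoic pivalic anhydride (not isolated) | COc1ccc(CCC(=O)OC(=O)C(C)(C)C)cc1OC | intermediate
4 | (S)-4-benzyl-3-[3-(3,4-dimethoxyphenyl)propanoyl]oxazolidin-2-one | COc1ccc(CCC(=O)N2[C@@H](Cc3ccccc3)COC2=O)cc1OC | intermediate
5 | tert-butyl bromoacetate | CC(C)(C)OC(=O)CBr | starting material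
6 | sodium (Z)-enolate of 4 (not isolated) | COc1ccc(C/C=C(\[O-])N2[C@@H](Cc3ccccc3)COC2=O)cc1OC.[Na+] | intermediate
7 | tert-butyl (R)-3-[(S)-4-benzyl-2-oxooxazolidine-3-carbonyl]-4-(3,4-dimethoxyphenyl)butanoate | COc1ccc(C[C@H](CC(=O)OC(C)(C)C)C(=O)N2[C@@H](Cc3ccccc3)COC2=O)cc1OC | intermediate
8 | (R)-4-tert-butoxy-2-(3,4-dimethoxybenzyl)-4-oxobutaneperoxoic acid (not isolated) | COc1ccc(C[C@H](CC(=O)OC(C)(C)C)C(=O)OO)cc1OC | intermediate
9 | (R)-4-tert-butoxy-2-(3,4-dimethoxybenzyl)-4-oxobutanoic acid | COc1ccc(C[C@H](CC(=O)OC(C)(C)C)C(=O)O)cc1OC | intermediate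
10 | tert-butyl (R)-4-(3,4-dimethoxyphenyl)-3-(hydroxymethyl)butanoate | COc1ccc(C[C@H](CC(=O)OC(C)(C)C)CO)cc1OC | intermediate
11 | (R)-4-(3,4-dimethoxybenzyl)dihydrofuran-2(3H)-one | COc1ccc(C[C@H]2COC(=O)C2)cc1OC | intermediate
12 | 3-hydroxy-4,5-dimethoxybenzaldehyde | COc1cc(C=O)cc(O)c1OC | starting material
13 | 3-(benzyloxy)-4,5-dimethoxybenzaldehyde | COc1cc(C=O)cc(OCc2ccccc2)c1OC | intermediate
14 | lithium enolate of 11, lithium (R)-4-(3,4-dimethoxybenzyl)-4,5-dihydrofuran-2-olate (not isolated) | COc1ccc(C[C@H]2COC([O-])=C2)cc1OC.[Li+] | intermediate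
15 | (3S,4R)-3-{[3-(benzyloxy)-4,5-dimethoxyphenyl](hydroxy)methyl}-4-(3,4-dimethoxybenzyl)dihydrofuran-2(3H)-one, carbinol epimer mixture | COc1ccc(C[C@H]2COC(=O)[C@@H]2C(O)c2cc(OCc3ccccc3)c(OC)c(OC)c2)cc1OC | intermediate
16 | (3S,4R)-4-(3,4-dimethoxybenzyl)-3-[hydroxy(3-hydroxy-4,5-dimethoxyphenyl)methyl]dihydrofuran-2(3H)-one, carbinol epimer mixture (not isolated) | COc1ccc(C[C@H]2COC(=O)[C@@H]2C(O)c2cc(O)c(OC)c(OC)c2)cc1OC | intermediate
17 | (3R,4R)-4-(3,4-dimethoxybenzyl)-3-(3-hydroxy-4,5-dimethoxybenzyl)dihydrofuran-2(3H)-one (CNP0246971.1) | COc1ccc(C[C@H]2COC(=O)[C@@H]2Cc2cc(O)c(OC)c(OC)c2)cc1OC | target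

**Summary**

Total step count: 8. Longest linear sequence: 7 steps (steps 1, 2, 3, 4, 5, 7, 8 from acid 1); step 6 is a one-step side branch.

Steps most likely to fail, with fallbacks:

Step 8 (one-pot hydrogenolysis). The acid needed to cleave the benzylic C–OH can instead trigger Friedel–Crafts closure onto the dimethoxyphenyl ring (aryltetralin), or the reaction can stall at 16. The fallback sets out from 15. Mesylation and E1cB elimination (MsCl, Et3N, CH2Cl2, 0 °C; then DBU) give (R,E)-3-[3-(benzyloxy)-4,5-dimethoxybenzylidene]-4-(3,4-dimethoxybenzyl)dihydrofuran-2(3H)-one F1. Acid-free hydrogenation (H2, Pd/C, EtOAc) saturates the alkene from the face away from the C4 benzyl group and cleaves the benzyl ether, giving mainly the 3,4-cis lactone (3S,4R)-4-(3,4-dimethoxybenzyl)-3-(3-hydroxy-4,5-dimethoxybenzyl)dihydrofuran-2(3H)-one F2. Equilibration at C3 (NaOMe, MeOH, rt; then aq. HCl to reclose any opened lactone) converts it into the more stable trans isomer, and the route is rejoined at 17. C4 is not acidic and keeps its configuration.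

Step 7 (aldol). Retro-aldol on warming or incomplete addition to the electron-rich aldehyde would cut the yield. The fallback sets out from 13 and replaces the aldol and hydrogenolysis by an enolate alkylation. NaBH4 in MeOH gives [3-(benzyloxy)-4,5-dimethoxyphenyl]methanol F3, and PBr3 in CH2Cl2 at 0 °C gives 1-(benzyloxy)-5-(bromomethyl)-2,3-dimethoxybenzene F4. Enolate 14 (from 11 with LiN(SiMe3)2 in THF/DMPU, −78 °C) is alkylated by F4 anti to the C4 benzyl group to give (3R,4R)-3-[3-(benzyloxy)-4,5-dimethoxybenzyl]-4-(3,4-dimethoxybenzyl)dihydrofuran-2(3H)-one F5. Neutral hydrogenolysis (H2, Pd/C, EtOAc) removes the benzyl ether, and the route is rejoined at 17.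

Step 2 (Evans alkylation). The bromoacetate is only moderately reactive and base-sensitive, so conversion or diastereoselectivity may fall short. The fallback sets out from 4 and uses an allyl group as a masked acetate. Enolate 6 with allyl bromide gives (S)-4-benzyl-3-[(S)-2-(3,4-dimethoxybenzyl)pent-4-enoyl]oxazolidin-2-one F6, with the same facial sense (the descriptor differs by priority only). LiBH4 (Et2O, 1 equiv H2O, 0 °C) removes the auxiliary reductively to give (S)-2-(3,4-dimethoxybenzyl)pent-4-en-1-ol F7. Oxidative alkene cleavage (OsO4 cat., NaIO4, 2,6-lutidine, dioxane/H2O) gives an aldehyde that closes to the lactol (4R)-4-(3,4-dimethoxybenzyl)tetrahydrofuran-2-ol F8. Fétizon oxidation (Ag2CO3 on Celite, toluene, reflux) gives the lactone, and the route is rejoined at 11.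

**Further compounds**

F1 | step 8 | (R,E)-3-[3-(benzyloxy)-4,5-dimethoxybenzylidene]-4-(3,4-dimethoxybenzyl)dihydrofuran-2(3H)-one | COc1ccc(C[C@H]2COC(=O)/C2=C/c2cc(OCc3ccccc3)c(OC)c(OC)c2)cc1OC
F2 | step 8 | (3S,4R)-4-(3,4-dimethoxybenzyl)-3-(3-hydroxy-4,5-dimethoxybenzyl)dihydrofuran-2(3H)-one (3,4-cis) | COc1ccc(C[C@H]2COC(=O)[C@H]2Cc2cc(O)c(OC)c(OC)c2)cc1OC
F3 | step 7 | [3-(benzyloxy)-4,5-dimethoxyphenyl]methanol | COc1cc(CO)cc(OCc2ccccc2)c1OC
F4 | step 7 | 1-(benzyloxy)-5-(bromomethyl)-2,3-dimethoxybenzene | COc1cc(CBr)cc(OCc2ccccc2)c1OC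
F5 | step 7 | (3R,4R)-3-[3-(benzyloxy)-4,5-dimethoxybenzyl]-4-(3,4-dimethoxybenzyl)dihydrofuran-2(3H)-one | COc1ccc(C[C@H]2COC(=O)[C@@H]2Cc2cc(OCc3ccccc3)c(OC)c(OC)c2)cc1OC
F6 | step 2 | (S)-4-benzyl-3-[(S)-2-(3,4-dimethoxybenzyl)pent-4-enoyl]oxazolidin-2-one | COc1ccc(C[C@H](CC=C)C(=O)N2[C@@H](Cc3ccccc3)COC2=O)cc1OC
F7 | step 2 | (S)-2-(3,4-dimethoxybenzyl)pent-4-en-1-ol | COc1ccc(C[C@H](CC=C)CO)cc1OC
F8 | step 2 | (4R)-4-(3,4-dimethoxybenzyl)tetrahydrofuran-2-ol (anomer mixture) | COc1ccc(C[C@H]2COC(O)C2)cc1OC
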